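**Synthesis proposal for CNP0373896.1, (1S,2S,4R,5R)-2-bromo-1-(bromomethyl)-1,4-dichloro-5-[(E)-2-chloroethenyl]-5-methylcyclohexane**

Numbering of the target, used for all intermediates: C1 = CCl bearing C7H2Br, C2 = CHBr, C3 = CH2, C4 = CHCl, C5 = quaternary carbon with methyl and the chlorovinyl group C1′H=C2′HCl, C6 = CH2. The enabling feature is that C4–Cl is cis to C1′ on the quaternary C5: with C1′ as a formyl carbon, C4/C5 is a β-chloro α-quaternary aldehyde, the product pattern of a chloronium semipinacol shift.
Cuts, in retrosynthetic order: C1–Cl (tertiary alcohol, retention), C1–C7 (bromomethyllithium on a C1 ketone), C2–Br (inversion of a Rubottom C2–OH), C1′=C2′ (Takai olefination of a C5 aldehyde). C4–Cl and the ring bond C5–C6 are then cut together, which re-expands the cyclohexane to a 2-methylcyclohept-2-enol whose carbinol carbon is C1′.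
The cycloheptenol is cut at C4=C5 (metathesis) and at C6–C1′ (aldol of hex-5-en-2-one with methacrolein).
Forward: the chain is joined at C6–C1′, the seven-membered ring is closed at C4=C5, and the chlorinative 1,2-shift of C6 from C1′ to C5 contracts it to the only ring of the target. All later steps are substitutions and additions on that cyclohexane.
Stereochemistry: the S carbinol comes from the diisopinocampheylboron aldol and is relayed to C4 and C5 in the ring contraction (Cl syn to OH, C6 anti to Cl) and then lost. C2 comes from Rubottom oxidation anti to the axial chlorovinyl group followed by SN2 inversion with bromide. C1 comes from equatorial carbenoid addition followed by chlorination with retention.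

Key step: step 6

Assumption: (+)-Ipc2BCl (from (−)-α-pinene) is taken to direct the methyl-ketone boron enolate to the Si face of methacrolein, which gives the S carbinol; if the opposite sense were found, the enantiomeric chloroborane would be used with no other change.

Step 1
Reactants: 1 hex-5-en-2-one; 2 methacrolein (2-methylprop-2-enal)
Product: 4 (3S)-3-hydroxy-2-methylnona-1,8-dien-5-one, via diisopinocampheylboron enolate 3 (not isolated)
Conditions: (+)-Ipc2BCl, Et3N, Et2O, 0 °C; then 2, −78 → −20 °C; MeOH, pH 7 buffer, H2O2, 0 °C
Reagents that add atoms: none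
Why: Paterson aldol of a methyl ketone, in which the chloroborane and Et3N enolise 1 at the methyl group and the boron enolate 3 adds through a cyclic transition state to the Si face of the α-branched enal (the aldehyde class for which this reagent is most selective), which should set the S carbinol, while the terminal alkenes are inert to the buffered peroxide work-up.

Step 2
Reactants: 4 (3S)-3-hydroxy-2-methylnona-1,8-dien-5-one
Product: 5 (3S)-3-[(tert-butyldimethylsilyl)oxy]-2-methylnona-1,8-dien-5-one
Conditions: TBSCl, imidazole, DMF, 0 °C → rt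
Reagents that add atoms: tert-butyldimethylsilyl chloride CC(C)(C)[Si](C)(C)Cl
Why: Standard silylation of a secondary alcohol, which removes the free β-hydroxy ketone (retro-aldol, dehydration) before the Lewis-acidic ketalisation and keeps the allylic oxygen from binding the ruthenium carbene later.

Step 3
Reactants: 5 (3S)-3-[(tert-butyldimethylsilyl)oxy]-2-methylnona-1,8-dien-5-one
Product: 6 2-(but-3-en-1-yl)-2-{(2S)-2-[(tert-butyldimethylsilyl)oxy]-3-methylbut-3-en-1-yl}-1,3-dioxolane
Conditions: TMSOCH2CH2OTMS, TMSOTf (5 mol %), CH2Cl2, −78 → −30 °C; pyridine quench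
Reagents that add atoms: 1,2-bis(trimethylsilyloxy)ethane C[Si](C)(C)OCCO[Si](C)(C)C
Why: Noyori aprotic ketalisation, in which the silyl triflate activates the ketone toward the bis-silylated glycol at low temperature with hexamethyldisiloxane as the only by-product, so that the allylic silyl ether does not ionise and neither alkene migrates.

Step 4
Reactants: 6 2-(but-3-en-1-yl)-2-{(2S)-2-[(tert-butyldimethylsilyl)oxy]-3-methylbut-3-en-1-yl}-1,3-dioxolane
Product: 7 tert-butyldimethyl{[(7S)-8-methyl-1,4-dioxaspiro[4.6]undec-8-en-7-yl]oxy}silane
Conditions: second-generation Grubbs catalyst (H2IMes)(PCy3)Cl2Ru=CHPh (5 mol %), CH2Cl2 (0.005 M), 40 °C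
Reagents that add atoms: none
Why: Ring-closing metathesis, in which the carbene loads on the monosubstituted alkene and closes onto the 1,1-disubstituted one to give the trisubstituted cycloheptene (C4=C5), helped by the quaternary ketal carbon in the tether and driven by loss of ethylene.

Step 5
Reactants: 7 tert-butyldimethyl{[(7S)-8-methyl-1,4-dioxaspiro[4.6]undec-8-en-7-yl]oxy}silane
Product: 8 (7S)-8-methyl-1,4-dioxaspiro[4.6]undec-8-en-7-ol
Conditions: TBAF, THF, 0 °C → rt
Reagents that add atoms: none
Why: Fluoride desilylation, which leaves the dioxolane and the alkene untouched and does not involve the carbinol stereocentre.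

Step 6
Reactants: 8 (7S)-8-methyl-1,4-dioxaspiro[4.6]undec-8-en-7-ol
Product: 9 (7R,8R)-8-chloro-7-methyl-1,4-dioxaspiro[4.5]decane-7-carbaldehyde
Conditions: t-BuOCl (1.05 equiv), powdered NaHCO3, CH2Cl2, −78 → −40 °C, dark
Reagents that add atoms: tert-butyl hypochlorite CC(C)(C)OCl
Why: Proposed new method: tert-butyl hypochlorite, held at the hydroxyl by hydrogen bonding or by exchange to the allylic hypochlorite, should pass electrophilic chlorine to C4 of the trisubstituted alkene so that charge develops at the tertiary C5, and the ring bond C1′–C6, which lies on the other face and overlaps with the alkene p orbitals, then shifts to C5 while the carbinol oxygen becomes the formyl oxygen and tert-butoxide takes up the proton. The nearest known reaction types are the halonium-triggered semipinacol rearrangement of allylic alcohols, shown for ring expansions and open-chain cases with N-chloro reagents among others, and the Lewis acid ring contraction of cis-2,3-epoxy cycloalkanol silyl ethers to formyl cycloalkanes with an α-quaternary carbon; a chlorinative contraction of a cycloheptenol has not been shown. No ring is closed by cyclisation: the cyclohexane results from a suprafacial 1,2-alkyl shift that forms C5–C6, breaks C1′–C6 and so contracts the seven-membered ring to the six-membered one. C4 is set by the face of chlorination (the hydroxyl face) and C5 by migration anti to chlorine, which places C4–Cl cis to the formyl group, and the absolute sense is handed on from the S carbinol, which is destroyed in the step. The step needs chlorination syn to the hydroxyl and migration of C6 instead of hydride: allylic 1,2-strain with the C5 methyl group keeps the carbinol hydrogen in the alkene plane, so the hydroxyl is pseudoaxial, the ring carbons fold to the opposite face and leave the hydroxyl face open, and only the C1′–C6 bond is placed to migrate. The dioxolane keeps the C1 oxygen from trapping the cation, and the product, an aldehyde without α-hydrogen, cannot lose HCl.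

Step 7
Reactants: 9 (7R,8R)-8-chloro-7-methyl-1,4-dioxaspiro[4.5]decane-7-carbaldehyde; 10 chloroform
Product: 12 (7R,8R)-8-chloro-7-[(E)-2-chloroethenyl]-7-methyl-1,4-dioxaspiro[4.5]decane, via chloromethylidene dichromium reagent 11 (not isolated)
Conditions: CrCl2 (6 equiv), CHCl3 (3 equiv), THF, 65 °C
Reagents that add atoms: none
Why: Takai chloro-olefination, in which CrCl2 reduces chloroform to the geminal dichromium reagent 11 that adds to the hindered, non-enolisable aldehyde and eliminates to the E chloroalkene; the secondary chloride and the dioxolane are inert to divalent chromium, and the step is placed here because no vicinal dihalide, which CrCl2 would reduce, is present yet.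

Step 8
Reactants: 12 (7R,8R)-8-chloro-7-[(E)-2-chloroethenyl]-7-methyl-1,4-dioxaspiro[4.5]decane
Product: 13 (3R,4R)-4-chloro-3-[(E)-2-chloroethenyl]-3-methylcyclohexan-1-one
Conditions: 2 M HCl, THF, rt
Reagents that add atoms: water O
Why: Acid hydrolysis of the dioxolane, under which nothing can epimerise or eliminate because C5 is quaternary and the C4 chloride is γ to the new carbonyl.

Step 9
Reactants: 13 (3R,4R)-4-chloro-3-[(E)-2-chloroethenyl]-3-methylcyclohexan-1-one
Product: 14 {[(4R,5R)-4-chloro-5-[(E)-2-chloroethenyl]-5-methylcyclohex-1-en-1-yl]oxy}trimethylsilane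
Conditions: TMSCl, LiN(iPr)2, THF, −78 °C (in situ quench)
Reagents that add atoms: chlorotrimethylsilane C[Si](C)(C)Cl
Why: Kinetic enolisation with in situ silylation, in which the amide removes a proton from the unhindered C2 methylene and not from the neopentyl C6, and the enolate is trapped as it forms, leaving no time for 1,3-elimination onto the C4 chloride or for attack on the chloroalkene.

Step 10
Reactants: 14 {[(4R,5R)-4-chloro-5-[(E)-2-chloroethenyl]-5-methylcyclohex-1-en-1-yl]oxy}trimethylsilane
Product: 16 (2R,4R,5R)-4-chloro-5-[(E)-2-chloroethenyl]-2-hydroxy-5-methylcyclohexan-1-one, via α-trimethylsilyloxy ketone 15 (not isolated)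
Conditions: mCPBA, CH2Cl2, −20 °C; then 1 M HCl, THF, 0 °C
Reagents that add atoms: 3-chloroperbenzoic acid OOC(=O)c1cccc(Cl)c1
Why: Rubottom oxidation, in which the peracid should attack the enol ether along the axial trajectory at C2 on the face opposite the axial chlorovinyl group on C5 (half-chair with equatorial C4–Cl), and silyl migration to 15 followed by acid cleavage gives the axial 2R hydroxy ketone.

Step 11
Reactants: 16 (2R,4R,5R)-4-chloro-5-[(E)-2-chloroethenyl]-2-hydroxy-5-methylcyclohexan-1-one
Product: 18 (2S,4R,5R)-2-bromo-4-chloro-5-[(E)-2-chloroethenyl]-5-methylcyclohexan-1-one, via α-keto triflate 17 (not isolated)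
Conditions: Tf2O, 2,6-lutidine, CH2Cl2, −78 °C; then LiBr, THF, −78 → −30 °C
Reagents that add atoms: lithium bromide [Li+].[Br-]
Why: SN2 displacement at an α-keto carbon, in which the axial triflate 17 is replaced by bromide with inversion to give the equatorial 2S bromide (the epimer that direct axial bromination of the enol ether would not give), with only a slight excess of LiBr at low temperature to limit epimerisation by halide exchange.

Step 12
Reactants: 18 (2S,4R,5R)-2-bromo-4-chloro-5-[(E)-2-chloroethenyl]-5-methylcyclohexan-1-one; 19 dibromomethane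
Product: 21 (1S,2S,4R,5R)-2-bromo-1-(bromomethyl)-4-chloro-5-[(E)-2-chloroethenyl]-5-methylcyclohexan-1-ol, via bromomethyllithium 20 (not isolated)
Conditions: CH2Br2 (3 equiv), n-BuLi (1.5 equiv, added last), THF, −78 °C; AcOH, −78 °C
Reagents that add atoms: none
Why: Barbier-type halomethyllithium addition, in which n-BuLi exchanges with CH2Br2 faster than it attacks the ketone and the carbenoid 20 adds along the equatorial trajectory because the axial one is blocked by the syn-axial chlorovinyl group on C5, setting C1 with an axial hydroxyl (1S); the cold acetic acid quench keeps the alkoxide from closing to the spiro-epoxide, and the cis C2 bromide cannot be displaced by it.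

Step 13
Reactants: 21 (1S,2S,4R,5R)-2-bromo-1-(bromomethyl)-4-chloro-5-[(E)-2-chloroethenyl]-5-methylcyclohexan-1-ol
Product: 23 (1S,2S,4R,5R)-2-bromo-1-(bromomethyl)-1,4-dichloro-5-[(E)-2-chloroethenyl]-5-methylcyclohexane (target CNP0373896.1), via tertiary chlorosulfite 22 (not isolated)
Conditions: SOCl2, CH2Cl2, −20 °C; then TiCl4 (10 mol %), −78 → −20 °C
Reagents that add atoms: thionyl chloride O=S(Cl)Cl
Why: Deoxychlorination with neighbouring-group participation, in which ionisation of the chlorosulfite 22 is assisted from the rear by the bromine of the bromomethyl group and chloride opens the spiro bromiranium ion at the tertiary carbon on the face the oxygen left, so C1 is chlorinated with retention (double inversion) to the axial chloride; front-side collapse of the chlorosulfite ion pair under TiCl4 catalysis leads to the same configuration.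

**Compound list**

1 | hex-5-en-2-one | CC(=O)CCC=C | starting material
2 | methacrolein (2-methylprop-2-enal) | CC(=C)C=O | starting material
3 | hexa-1,5-dien-2-yl diisopinocampheylborinate (boron enolate of 1, Ipc groups from (−)-α-pinene) | C=CCCC(=C)OB([C@H]1C[C@H]2C[C@@H]([C@@H]1C)C2(C)C)[C@H]1C[C@H]2C[C@@H]([C@@H]1C)C2(C)C | intermediate
4 | (3S)-3-hydroxy-2-methylnona-1,8-dien-5-one | C=CCCC(=O)C[C@H](O)C(C)=C | intermediate
5 | (3S)-3-[(tert-butyldimethylsilyl)oxy]-2-methylnona-1,8-dien-5-one | C=CCCC(=O)C[C@H](O[Si](C)(C)C(C)(C)C)C(C)=C | intermediate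
6 | 2-(but-3-en-1-yl)-2-{(2S)-2-[(tert-butyldimethylsilyl)oxy]-3-methylbut-3-en-1-yl}-1,3-dioxolane | C=CCCC1(OCCO1)C[C@H](O[Si](C)(C)C(C)(C)C)C(C)=C | intermediate
7 | tert-butyldimethyl{[(7S)-8-methyl-1,4-dioxaspiro[4.6]undec-8-en-7-yl]oxy}silane | CC1=CCCC2(OCCO2)C[C@@H]1O[Si](C)(C)C(C)(C)C | intermediate
8 | (7S)-8-methyl-1,4-dioxaspiro[4.6]undec-8-en-7-ol | CC1=CCCC2(OCCO2)C[C@@H]1O | intermediate
9 | (7R,8R)-8-chloro-7-methyl-1,4-dioxaspiro[4.5]decane-7-carbaldehyde (Cl cis to CHO) | C[C@]1(C=O)CC2(OCCO2)CC[C@H]1Cl | intermediate
10 | chloroform | ClC(Cl)Cl | starting material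
11 | (chloromethylene)bis(dichlorochromium), ClCH(CrCl2)2, THF ligands omitted | ClC([Cr](Cl)Cl)[Cr](Cl)Cl | intermediate
12 | (7R,8R)-8-chloro-7-[(E)-2-chloroethenyl]-7-methyl-1,4-dioxaspiro[4.5]decane | C[C@]1(/C=C/Cl)CC2(OCCO2)CC[C@H]1Cl | intermediate
13 | (3R,4R)-4-chloro-3-[(E)-2-chloroethenyl]-3-methylcyclohexan-1-one | C[C@]1(/C=C/Cl)CC(=O)CC[C@H]1Cl | intermediate
14 | {[(4R,5R)-4-chloro-5-[(E)-2-chloroethenyl]-5-methylcyclohex-1-en-1-yl]oxy}trimethylsilane | C[C@]1(/C=C/Cl)CC(O[Si](C)(C)C)=CC[C@H]1Cl | intermediate
15 | (2R,4R,5R)-4-chloro-5-[(E)-2-chloroethenyl]-5-methyl-2-[(trimethylsilyl)oxy]cyclohexan-1-one | C[C@]1(/C=C/Cl)CC(=O)[C@H](O[Si](C)(C)C)C[C@H]1Cl | intermediate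
16 | (2R,4R,5R)-4-chloro-5-[(E)-2-chloroethenyl]-2-hydroxy-5-methylcyclohexan-1-one (axial OH) | C[C@]1(/C=C/Cl)CC(=O)[C@H](O)C[C@H]1Cl | intermediate
17 | (2R,4R,5R)-4-chloro-5-[(E)-2-chloroethenyl]-5-methyl-2-[(trifluoromethanesulfonyl)oxy]cyclohexan-1-one | C[C@]1(/C=C/Cl)CC(=O)[C@H](OS(=O)(=O)C(F)(F)F)C[C@H]1Cl | intermediate
18 | (2S,4R,5R)-2-bromo-4-chloro-5-[(E)-2-chloroethenyl]-5-methylcyclohexan-1-one (equatorial Br) | C[C@]1(/C=C/Cl)CC(=O)[C@@H](Br)C[C@H]1Cl | intermediate
19 | dibromomethane | BrCBr | starting material
20 | bromomethyllithium | [Li]CBr | intermediate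
21 | (1S,2S,4R,5R)-2-bromo-1-(bromomethyl)-4-chloro-5-[(E)-2-chloroethenyl]-5-methylcyclohexan-1-ol | C[C@]1(/C=C/Cl)C[C@](O)(CBr)[C@@H](Br)C[C@H]1Cl | intermediate
22 | chlorosulfite ester of 21 at the C1 oxygen | C[C@]1(/C=C/Cl)C[C@](OS(=O)Cl)(CBr)[C@@H](Br)C[C@H]1Cl | intermediate
23 | (1S,2S,4R,5R)-2-bromo-1-(bromomethyl)-1,4-dichloro-5-[(E)-2-chloroethenyl]-5-methylcyclohexane (CNP0373896.1) | C[C@]1(/C=C/Cl)C[C@](Cl)(CBr)[C@@H](Br)C[C@H]1Cl | target

**Step count and risks**

Total step count: 13. Longest linear sequence: 13 steps (from 1 and 2 to 23).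

Steps most likely to fail:

1. Step 6 (Proposed new method). What may go wrong: loss of an allylic proton from the chloronium ion (ene-type allylic chlorination), oxidation of the carbinol through its hypochlorite, or chlorination on the face away from the hydroxyl, which would carry part of the material into the enantiomeric series. The fallback uses known reactions, leaves the route at 8 and returns at 12. Hydroxyl-directed epoxidation (VO(acac)2, t-BuOOH, CH2Cl2) should give the syn epoxy alcohol F1, and silylation (TBSOTf, 2,6-lutidine) the epoxy silyl ether F2. Rearrangement with the bulky aluminium Lewis acid MeAl(OAr)2 (Ar = 4-bromo-2,6-di-tert-butylphenyl) at −78 °C is the established ring contraction of cis-2,3-epoxy cycloalkanol silyl ethers; C6 migrates anti to the epoxide oxygen and the product should be the cis β-silyloxy aldehyde F3, with C5 configured as in 9. Takai chloro-olefination (CrCl2, CHCl3) would then give the chlorovinyl silyl ether F4 and TBAF the secondary alcohol F5. Chlorination with retention at C4 (SOCl2, then catalytic TiCl4 at −78 °C, front-side collapse of the chlorosulfite as known for cyclic secondary alcohols) returns to 12.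

2. Step 13. What may go wrong: proton loss from the ionising tertiary centre, opening of the bromiranium ion by chloride at the primary carbon (bromine and chlorine transposed), or failure of the hindered axial alcohol to form the chlorosulfite. The fallback leaves the route at 18 and returns at 23. Peterson methylenation (Me3SiCH2Li, CeCl3, THF, −78 °C) should give the β-hydroxy silane F6, and elimination with BF3·OEt2 (CH2Cl2, −40 °C) the 2-bromo-1-methylenecyclohexane F7, which is used at once because the allylic bromide can transpose. Markovnikov bromochlorination with Bu4N+ BrCl2− in CH2Cl2 follows: the bromonium ion should form on the open equatorial face and chloride should enter the tertiary carbon anti to it, which is the configuration of 23.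

3. Step 12. What may go wrong: bromine–lithium exchange or enolisation at the α-bromo ketone by the alkyllithium or the carbenoid instead of carbonyl addition, and closure of the adduct alkoxide to an epoxide before the quench. The fallback leaves the route at 18 and returns at 21. Diazomethane (Et2O/MeOH, 0 °C) converts α-halo ketones into epoxides without a basic or halophilic organometallic and should add equatorially to give the spiro-epoxide F8. LiBr and AcOH in THF then open it at the primary carbon to the bromohydrin 21.

**Further compounds**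

F1 | step 6 | syn epoxy alcohol: 8,9-epoxide of 8 on the face of the C7 hydroxyl | C[C@@]12O[C@@H]1CCC3(OCCO3)C[C@@H]2O
F2 | step 6 | epoxy silyl ether: tert-butyldimethylsilyl ether of F1 | C[C@@]12O[C@@H]1CCC3(OCCO3)C[C@@H]2O[Si](C)(C)C(C)(C)C
F3 | step 6 | cis β-silyloxy aldehyde: (7S,8R)-8-[(tert-butyldimethylsilyl)oxy]-7-methyl-1,4-dioxaspiro[4.5]decane-7-carbaldehyde | C[C@]1(C=O)CC2(OCCO2)CC[C@H]1O[Si](C)(C)C(C)(C)C
F4 | step 6 | chlorovinyl silyl ether: tert-butyl{[(7R,8R)-7-[(E)-2-chloroethenyl]-7-methyl-1,4-dioxaspiro[4.5]decan-8-yl]oxy}dimethylsilane | C[C@]1(/C=C/Cl)CC2(OCCO2)CC[C@H]1O[Si](C)(C)C(C)(C)C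
F5 | step 6 | secondary alcohol: (7R,8R)-7-[(E)-2-chloroethenyl]-7-methyl-1,4-dioxaspiro[4.5]decan-8-ol | C[C@]1(/C=C/Cl)CC2(OCCO2)CC[C@H]1O
F6 | step 13 | β-hydroxy silane: adduct of 18 with Me3SiCH2 at C1, axial hydroxyl | C[C@]1(/C=C/Cl)C[C@](O)(C[Si](C)(C)C)[C@@H](Br)C[C@H]1Cl
F7 | step 13 | 2-bromo-1-methylenecyclohexane: (1S,4R,5R)-1-bromo-5-chloro-4-[(E)-2-chloroethenyl]-4-methyl-2-methylidenecyclohexane | C[C@]1(/C=C/Cl)CC(=C)[C@@H](Br)C[C@H]1Cl
F8 | step 12 | spiro-epoxide: 1-oxaspiro[2.5]octane from 18, epoxide oxygen axial at C1 | C[C@]1(/C=C/Cl)C[C@]2(CO2)[C@@H](Br)C[C@H]1Cl
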